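**Retrosynthetic overview**

- Target 15 ⇐ BBr3 demethylation of hexamethyl ether 14 ⇐ saponification and decarboxylation of resorcylate 12; the ester on C6 of ring C is a traceless activating group.
- Ring C (the 3,4,5-trihydroxyphenyl ring, the only ring built and the last in place) ⇐ [3+3] Michael–Claisen annulation. C1 (the ether carbon), C2 and C3 are the β, α and ester carbons of aryloxypropiolate 9; C6, C5 and C4 are C2, the ketone carbon and the methoxymethylene carbon of keto ester 10. Bonds C1–C6 and C3–C4 are formed, so the oxygens on C1, C3, C4 and C5 all arrive with the two open-chain partners.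
- Ynoate 9 ⇐ (E)-1,2-dichlorovinyl ether 7 ⇐ phenol 5 + trichloroethylene 6; the hindered ring B oxygen flanked by two ortho oxygens is alkynylated and never arylated.
- Phenol 5 ⇐ hydrogenolysis of benzyl ether 4 ⇐ copper coupling of 2,4,6-trimethoxyphenol 3 (ring A) with benzyl-protected bromide 2 (ring B, from 1); rings A and B are bought as arenes.

Key step: step 6

Assumption: phenols 1 and 3 are taken as purchased, and adduct 11, which exists in the flask as an enolate with interconverting alkene geometries and no fixed configuration at C4, is drawn as the E isomer that can cyclise.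

**Route**

Step 1
Reactants: 1 4-bromo-2,6-dimethoxyphenol
Product: 2 2-(benzyloxy)-5-bromo-1,3-dimethoxybenzene
Conditions: BnBr, K2CO3, DMF, rt
Reagents that add atoms: benzyl bromide, BrCc1ccccc1
Why: Williamson O-alkylation of the phenoxide masks the phenol so that the bromide can enter the copper coupling without self-condensation.

Step 2
Reactants: 2 2-(benzyloxy)-5-bromo-1,3-dimethoxybenzene; 3 2,4,6-trimethoxyphenol
Product: 4 2-(benzyloxy)-1,3-dimethoxy-5-(2,4,6-trimethoxyphenoxy)benzene
Conditions: CuI (10 mol %), picolinic acid (20 mol %), K3PO4, DMSO, 100 °C, Ar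
Reagents that add atoms: none
Why: Ullmann diaryl ether synthesis with monovalent copper and picolinic acid, a system suited to di-ortho-substituted phenols, should work here because the bromide of 2 has two free ortho positions and all the hindrance sits on the phenol partner.

Step 3
Reactants: 4 2-(benzyloxy)-1,3-dimethoxy-5-(2,4,6-trimethoxyphenoxy)benzene
Product: 5 2,6-dimethoxy-4-(2,4,6-trimethoxyphenoxy)phenol
Conditions: H2 (1 atm), 10% Pd/C, EtOAc–MeOH, rt
Reagents that add atoms: none
Why: Hydrogenolysis of the benzyl ether over palladium on carbon leaves the diaryl ether and the methyl ethers untouched.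

Step 4
Reactants: 5 2,6-dimethoxy-4-(2,4,6-trimethoxyphenoxy)phenol; 6 trichloroethylene
Product: 7 2-{[(E)-1,2-dichloroethenyl]oxy}-1,3-dimethoxy-5-(2,4,6-trimethoxyphenoxy)benzene
Conditions: K2CO3, DMF, 70 °C, Ar
Reagents that add atoms: none
Why: Base converts trichloroethylene into dichloroacetylene, to which the phenoxide adds in anti fashion to give the (E)-1,2-dichlorovinyl ether; the small linear electrophile should tolerate the two ortho methoxy groups that would hinder an arylation.

Step 5
Reactants: 7 2-{[(E)-1,2-dichloroethenyl]oxy}-1,3-dimethoxy-5-(2,4,6-trimethoxyphenoxy)benzene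
Product: 9 methyl 3-[2,6-dimethoxy-4-(2,4,6-trimethoxyphenoxy)phenoxy]prop-2-ynoate, via lithium aryloxyacetylide 8 (not isolated)
Conditions: n-BuLi (2.2 equiv), THF, −78 → −40 °C; cannulated into ClCO2Me (3 equiv), THF, −78 → 0 °C; quick filtration through neutral alumina
Reagents that add atoms: methyl chloroformate, COC(=O)Cl
Why: n-BuLi removes the vinyl proton, LiCl is lost to give the chloroalkynyl ether, and lithium–chlorine exchange gives acetylide 8, which the chloroformate acylates on carbon (acetylide acylation); at −78 °C the vinyl deprotonation should outrun ortho-lithiation of the methoxylated rings.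

Step 6
Reactants: 9 methyl 3-[2,6-dimethoxy-4-(2,4,6-trimethoxyphenoxy)phenoxy]prop-2-ynoate; 10 methyl 4-methoxy-3-oxobutanoate
Product: 12 methyl 6-[2,6-dimethoxy-4-(2,4,6-trimethoxyphenoxy)phenoxy]-2,4-dihydroxy-3-methoxybenzoate, via Michael adduct 11 (not isolated)
Conditions: 10 (1.0 equiv), NaH (1.0 equiv), THF, 0 °C; 9, −78 → −20 °C; LiN(iPr)2 (LDA, 2.2 equiv), −78 °C → rt; aq HCl
Reagents that add atoms: none
Why: Proposed new method: the sodium enolate of 10 adds through its C2 to the β-carbon of push–pull ynoate 9, the carbon that carries the aryloxy group, and proton transfer gives the doubly stabilised anion of adduct 11, whose alkene geometry is free to equilibrate through the dienolate. LDA then deprotonates the methoxymethylene carbon, and this more reactive carbanion attacks the acrylate ester carbonyl in a 6-exo-trig Claisen closure of ring C, so that C1–C6 and C3–C4 are made in one flask; loss of methoxide and enolisation of the cyclohexadienone give the resorcylate. The closest known reaction type is the Michael–Claisen (Michael–Dieckmann) [3+3] synthesis of resorcinols from 3-oxoglutarate or β-keto ester anions and alkyl-substituted alkynoates; an aryloxy-substituted ynoate paired with a 4-alkoxyacetoacetate has not been shown. No stereocentre is formed. Regioselectivity requires that C2 and not C4 of the keto ester attacks first, which is secured by having only the monoanion present in the Michael stage; chemoselectivity requires C-acylation instead of O-acylation to a 2-pyranone and retention of the aryloxy group, which is secured by forming the dianion with a non-nucleophilic amide at low temperature, with one equivalent of carbon nucleophile and no alkoxide present before ring closure.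

Step 7
Reactants: 12 methyl 6-[2,6-dimethoxy-4-(2,4,6-trimethoxyphenoxy)phenoxy]-2,4-dihydroxy-3-methoxybenzoate
Product: 14 5-[2,6-dimethoxy-4-(2,4,6-trimethoxyphenoxy)phenoxy]-2-methoxybenzene-1,3-diol, via resorcylic acid 13 (not isolated)
Conditions: KOH, MeOH–H2O (degassed), reflux, Ar; then aq HCl to pH 2, 80 °C
Reagents that add atoms: none
Why: Saponification gives the 2,4-dihydroxy-6-aryloxybenzoic acid, which, like other phloroglucinol-type carboxylic acids, should lose CO2 on warming in acid through ipso-protonation of the electron-rich ring (protodecarboxylation).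

Step 8
Reactants: 14 5-[2,6-dimethoxy-4-(2,4,6-trimethoxyphenoxy)phenoxy]-2-methoxybenzene-1,3-diol
Product: 15 5-[2,6-dihydroxy-4-(2,4,6-trihydroxyphenoxy)phenoxy]benzene-1,2,3-triol
Conditions: BBr3 (12 equiv), CH2Cl2, −78 °C → rt, Ar; MeOH, then H2O; product handled under Ar
Reagents that add atoms: none
Why: BBr3 cleavage of aryl methyl ethers (bromide attacks the methyl group of each O–B adduct) should remove all six methyl groups while the two diaryl ether bonds, which offer no SN2 site, stay intact.

**Compound list**

1 | 4-bromo-2,6-dimethoxyphenol | COc1cc(Br)cc(OC)c1O | starting material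
2 | 2-(benzyloxy)-5-bromo-1,3-dimethoxybenzene | COc1cc(Br)cc(OC)c1OCc1ccccc1 | intermediate
3 | 2,4,6-trimethoxyphenol | COc1cc(OC)c(O)c(OC)c1 | starting material
4 | 2-(benzyloxy)-1,3-dimethoxy-5-(2,4,6-trimethoxyphenoxy)benzene | COc1cc(Oc2c(OC)cc(OC)cc2OC)cc(OC)c1OCc1ccccc1 | intermediate
5 | 2,6-dimethoxy-4-(2,4,6-trimethoxyphenoxy)phenol | COc1cc(Oc2c(OC)cc(OC)cc2OC)cc(OC)c1O | intermediate
6 | trichloroethylene | ClC=C(Cl)Cl | starting material
7 | 2-{[(E)-1,2-dichloroethenyl]oxy}-1,3-dimethoxy-5-(2,4,6-trimethoxyphenoxy)benzene | Cl/C=C(/Cl)Oc1c(OC)cc(Oc2c(OC)cc(OC)cc2OC)cc1OC | intermediate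
8 | lithium 2-[2,6-dimethoxy-4-(2,4,6-trimethoxyphenoxy)phenoxy]ethynide (formed in the flask) | [Li]C#COc1c(OC)cc(Oc2c(OC)cc(OC)cc2OC)cc1OC | intermediate
9 | methyl 3-[2,6-dimethoxy-4-(2,4,6-trimethoxyphenoxy)phenoxy]prop-2-ynoate | COC(=O)C#COc1c(OC)cc(Oc2c(OC)cc(OC)cc2OC)cc1OC | intermediate
10 | methyl 4-methoxy-3-oxobutanoate | COCC(=O)CC(=O)OC | starting material
11 | dimethyl (2E)-3-[2,6-dimethoxy-4-(2,4,6-trimethoxyphenoxy)phenoxy]-4-(methoxyacetyl)pent-2-enedioate (formed in the flask as its enolate) | COCC(=O)C(C(=O)OC)/C(Oc1c(OC)cc(Oc2c(OC)cc(OC)cc2OC)cc1OC)=C\C(=O)OC | intermediate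
12 | methyl 6-[2,6-dimethoxy-4-(2,4,6-trimethoxyphenoxy)phenoxy]-2,4-dihydroxy-3-methoxybenzoate | COC(=O)c1c(O)c(OC)c(O)cc1Oc1c(OC)cc(Oc2c(OC)cc(OC)cc2OC)cc1OC | intermediate
13 | 6-[2,6-dimethoxy-4-(2,4,6-trimethoxyphenoxy)phenoxy]-2,4-dihydroxy-3-methoxybenzoic acid (formed in the flask) | OC(=O)c1c(O)c(OC)c(O)cc1Oc1c(OC)cc(Oc2c(OC)cc(OC)cc2OC)cc1OC | intermediate
14 | 5-[2,6-dimethoxy-4-(2,4,6-trimethoxyphenoxy)phenoxy]-2-methoxybenzene-1,3-diol | COc1c(O)cc(Oc2c(OC)cc(Oc3c(OC)cc(OC)cc3OC)cc2OC)cc1O | intermediate
15 | 5-[2,6-dihydroxy-4-(2,4,6-trihydroxyphenoxy)phenoxy]benzene-1,2,3-triol | Oc1cc(O)c(Oc2cc(O)c(Oc3cc(O)c(O)c(O)c3)c(O)c2)c(O)c1 | target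

**Step count**

Total steps: 8. Longest linear sequence: 8 steps (1 → 2 → 4 → 5 → 7 → 9 → 12 → 14 → 15).

**Steps most likely to fail**

1. Step 6. Three processes could defeat it:
   - the aryloxide could be expelled from the first-formed allenolate or from the adduct anion (net addition–elimination);
   - the enolate oxygen could acylate to give a 2-pyranone;
   - the dianion could fail to close onto the deactivated, anion-conjugated ester.

   Fallback (known chemistry): ring C is attached ready-made. The fallback sets out from phenol 5, which is coupled with 5-iodo-1,2,3-trimethoxybenzene under the conditions of step 2 (CuI, picolinic acid, K3PO4, DMSO, 100 °C). This Ullmann ether synthesis with a di-ortho-substituted phenol should give the heptamethyl ether 1,3-dimethoxy-5-(2,4,6-trimethoxyphenoxy)-2-(3,4,5-trimethoxyphenoxy)benzene F1. BBr3 in CH2Cl2, as in step 8, then cleaves all seven methyl ethers, and the route is rejoined at target 15.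

2. Step 5. The push–pull ynoate may hydrate or oligomerise during work-up and purification, and excess n-BuLi may lithiate the rings between their ether oxygens.

   Fallback: the ynoate is replaced by a β-chloroacrylate of the same oxidation level, made without organolithium reagents. The fallback sets out from phenol 5. Its sodium salt (NaH, DMF, 0 °C) displaces one chloride of methyl 3,3-dichloroprop-2-enoate F2 (from 3,3-dichloroacrylic acid, MeOH, catalytic H2SO4) by addition–elimination. This should give methyl 3-chloro-3-[2,6-dimethoxy-4-(2,4,6-trimethoxyphenoxy)phenoxy]prop-2-enoate F3 as a mixture of geometric isomers. The sodium enolate of 10 (THF, 0 °C) then displaces the remaining chloride, the better leaving group, and the route is rejoined at Michael adduct 11, which is taken on to 12 with LDA as in step 6.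

3. Step 2. Oxidative addition of the electron-rich bromide may be slow, and the hindered, easily oxidised phenol 3 may decompose at 100 °C.

   Fallback: the ether bond is formed by oxidative coupling at room temperature. The fallback sets out from bromide 2. Bromine–lithium exchange (n-BuLi, THF, −78 °C), B(OiPr)3 and aqueous acid give [4-(benzyloxy)-3,5-dimethoxyphenyl]boronic acid F4. Chan–Lam–Evans coupling of F4 with phenol 3 (Cu(OAc)2 20 mol %, pyridine, 4 Å molecular sieves, CH2Cl2, dry air, rt), a reaction type that tolerates di-ortho-substituted phenols, should give benzyl ether 4, where the route is rejoined.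

**Further compounds**

F1 | step 6 | 1,3-dimethoxy-5-(2,4,6-trimethoxyphenoxy)-2-(3,4,5-trimethoxyphenoxy)benzene | COc1cc(Oc2c(OC)cc(Oc3c(OC)cc(OC)cc3OC)cc2OC)cc(OC)c1OC
F2 | step 5 | methyl 3,3-dichloroprop-2-enoate | COC(=O)C=C(Cl)Cl
F3 | step 5 | methyl 3-chloro-3-[2,6-dimethoxy-4-(2,4,6-trimethoxyphenoxy)phenoxy]prop-2-enoate (mixture of geometric isomers) | COC(=O)C=C(Cl)Oc1c(OC)cc(Oc2c(OC)cc(OC)cc2OC)cc1OC
F4 | step 2 | [4-(benzyloxy)-3,5-dimethoxyphenyl]boronic acid | COc1cc(B(O)O)cc(OC)c1OCc1ccccc1
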